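Cuts: first the pyran ring (O1–C2 and C4–C4a), then the benzene ring at C6–C7, then the C6–C(=O)Ph bond and the C8–CH2 bond of the prenyl group. What remains is triacetic acid lactone.
Enabling feature: along C7–C8–C8a–C4a–C5–C6–C(=O)Ph the oxygens sit on C7, C8a, C5 and the ketone carbon, that is on alternate carbons. The prenyl group sits on C8, next to the chain end C7. The carbocycle is therefore a folded 2-prenyl-3,5,7-trioxo-7-phenylheptanoate, which can be stored as a 4-hydroxy-2-pyrone.
Forward: the purchased pyrone is prenylated at its C3 and benzoylated at its C6 methyl group. The lactone is then opened and the chain closed to the benzene ring. The 2,2-dimethylpyran ring is fused on last, through the oxygen para to the ketone and the one unsubstituted ring carbon.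
Stereochemistry: none to set. The target has no stereocentre, and its ring alkene C3=C4 is cis by necessity.

Key step: step 3

Remark: the SMILES carries no stereodescriptor and the molecule has no stereogenic element, so "single enantiomer" is taken to mean the achiral compound itself.

Step 1
Reactants: 1 4-hydroxy-6-methyl-2H-pyran-2-one (triacetic acid lactone); 2 1-bromo-3-methylbut-2-ene (prenyl bromide)
Product: 4 4-hydroxy-6-methyl-3-(3-methylbut-2-enyl)-2H-pyran-2-one, via O-prenyl ether 3 (not isolated)
Conditions: 1 (1.5 equiv), KHCO3 (1.0 equiv), 2 (1.0 equiv), DMF, rt; then Pd(PPh3)4 (3 mol %), 50 °C, Ar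
Reagents that add atoms: none
Why: Tsuji–Trost allylation under thermodynamic control: direct alkylation of the ambident pyronate gives much O-prenyl ether 3, but Pd(0) re-ionises this vinylogous allyl ester and the soft pyronate then attacks the unsubstituted end of the π-prenyl complex through C3 (a known O-to-C allyl transfer of 4-allyloxy-2-pyrones), while the excess of the more acidic 1 keeps 4 largely protonated and so limits a second alkylation.

Step 2
Reactants: 4 4-hydroxy-6-methyl-3-(3-methylbut-2-enyl)-2H-pyran-2-one; 5 methyl benzoate
Product: 6 4-hydroxy-3-(3-methylbut-2-enyl)-6-(2-oxo-2-phenylethyl)-2H-pyran-2-one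
Conditions: LDA (3.3 equiv), THF, −78 °C; then 5 (1.05 equiv), −78 to 0 °C; 1 M HCl
Reagents that add atoms: none
Why: Crossed Claisen acylation of the oxygen/C6-methyl dianion, a known reaction of 4-hydroxy-6-methyl-2-pyrones: the more basic terminal carbanion attacks the non-enolisable ester, and the third equivalent of base takes up the acidic phenacyl proton so that the product does not quench the dianion.

Step 3
Reactants: 6 4-hydroxy-3-(3-methylbut-2-enyl)-6-(2-oxo-2-phenylethyl)-2H-pyran-2-one
Product: 8 2,4,6-trihydroxy-3-(3-methylbut-2-enyl)benzophenone, via triketo ester 7 (not isolated)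
Conditions: Mg(OMe)2 (5 equiv, commercial solution in MeOH), MeOH, reflux, Ar; then cold 1 M HCl to pH 3
Reagents that add atoms: magnesium methoxide, C[O-].C[O-].[Mg+2] (supplies the methoxy group of 7, which is lost again on the way to 8)
Why: Methoxide adds to the lactone carbonyl of the magnesium pyronate and the ring oxygen leaves as an enolate, giving triketo ester 7 as a magnesium polyenolate; the carbon between the benzoyl group and the neighbouring ketone then attacks the ester carbonyl, methoxide is expelled, and the resulting 2-benzoylcyclohexane-1,3,5-trione enolises three times to the benzene ring. The closest known reaction type is the magnesium-alkoxide-induced Claisen (Dieckmann-type) cyclisation of 4-hydroxy-6-(2-oxoalkyl)-2-pyrones and of 3,5,7-triketo esters to acylphloroglucinols. The single ring closes in the 6-exo-trig mode at the ester carbonyl and creates the bond that is C6–C7 of the chromene; no stereocentre is formed, and the labile one at C2 of 7 vanishes on aromatisation. The selectivity needed is Claisen over aldol folding: attack of the ester α-carbon on the benzoyl ketone would make a quaternary carbon bearing prenyl and CO2Me that cannot aromatise, so that addition stays reversible, while the Claisen product leaves the equilibrium as a stable magnesium phloroglucinolate. The prenyl group also makes C2 of 7 less acidic, which leaves the ester carbonyl less deactivated by enolate formation, and magnesium chelation of the 1,3-dicarbonyl units holds the chain folded and shields it from retro-Claisen cleavage.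

Step 4
Reactants: 8 2,4,6-trihydroxy-3-(3-methylbut-2-enyl)benzophenone; 9 3-chloro-3-methylbut-1-yne
Product: 10 2,6-dihydroxy-4-(2-methylbut-3-yn-2-yloxy)-3-(3-methylbut-2-enyl)benzophenone
Conditions: 9 (1.2 equiv), K2CO3 (1.1 equiv), KI (10 mol %), CuI (2 mol %), acetone, 50 °C, Ar
Reagents that add atoms: none
Why: Williamson-type O-propargylation through the copper allenylidene of the tertiary chloride: about one equivalent of weak base ionises only the most acidic hydroxyl, the one para to the ketone, whereas the 2- and 6-hydroxyls flank the benzoyl group, share its hydrogen bond and are more hindered, as in the known 4-O-alkylations of 2,4,6-trihydroxyphenyl ketones.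

Step 5
Reactants: 10 2,6-dihydroxy-4-(2-methylbut-3-yn-2-yloxy)-3-(3-methylbut-2-enyl)benzophenone
Product: 13 6-benzoyl-5,7-dihydroxy-2,2-dimethyl-8-(3-methylbut-2-enyl)-2H-chromene (target), via allenylphenol 11 (not isolated), via o-quinone methide 12 (not isolated)
Conditions: o-xylene (dilute, base-free), 140 °C, Ar
Reagents that add atoms: none
Why: Aromatic propargyl Claisen rearrangement to the free carbon C5 (the shift to the prenyl-bearing C3 is reversible and leads nowhere), enolisation to 11, [1,5]-hydrogen shift to the (Z)-o-quinone methide 12 and oxa-6π electrocyclisation form the standard path from aryl 1,1-dimethylpropargyl ethers to 2,2-dimethylchromenes, and the base-free non-polar medium keeps the ortho hydroxyls engaged by the ketone and slows proton exchange, so the free para hydroxyl next to the allene should deliver the hydrogen and become O1.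

Compound list
1 | 4-hydroxy-6-methyl-2H-pyran-2-one (triacetic acid lactone) | CC1=CC(O)=CC(=O)O1 | starting material
2 | 1-bromo-3-methylbut-2-ene (prenyl bromide) | CC(C)=CCBr | starting material
3 | 6-methyl-4-(3-methylbut-2-enyloxy)-2H-pyran-2-one | CC(C)=CCOC1=CC(=O)OC(C)=C1 | intermediate (not isolated)
4 | 4-hydroxy-6-methyl-3-(3-methylbut-2-enyl)-2H-pyran-2-one | CC(C)=CCC1=C(O)C=C(C)OC1=O | intermediate
5 | methyl benzoate | COC(=O)c1ccccc1 | starting material
6 | 4-hydroxy-3-(3-methylbut-2-enyl)-6-(2-oxo-2-phenylethyl)-2H-pyran-2-one | CC(C)=CCC1=C(O)C=C(CC(=O)c2ccccc2)OC1=O | intermediate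
7 | methyl 2-(3-methylbut-2-enyl)-3,5,7-trioxo-7-phenylheptanoate (C2 racemic and labile; present as magnesium enolate) | COC(=O)C(CC=C(C)C)C(=O)CC(=O)CC(=O)c1ccccc1 | intermediate (not isolated)
8 | 2,4,6-trihydroxy-3-(3-methylbut-2-enyl)benzophenone | CC(C)=CCc1c(O)cc(O)c(C(=O)c2ccccc2)c1O | intermediate
9 | 3-chloro-3-methylbut-1-yne | CC(C)(Cl)C#C | starting material
10 | 2,6-dihydroxy-4-(2-methylbut-3-yn-2-yloxy)-3-(3-methylbut-2-enyl)benzophenone | CC(C)=CCc1c(OC(C)(C)C#C)cc(O)c(C(=O)c2ccccc2)c1O | intermediate
11 | 2,4,6-trihydroxy-3-(3-methylbuta-1,2-dienyl)-5-(3-methylbut-2-enyl)benzophenone | CC(C)=CCc1c(O)c(C=C=C(C)C)c(O)c(C(=O)c2ccccc2)c1O | intermediate (not isolated)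
12 | (6Z)-4-benzoyl-3,5-dihydroxy-2-(3-methylbut-2-enyl)-6-(3-methylbut-2-enylidene)cyclohexa-2,4-dien-1-one | CC(C)=CCC1=C(O)C(C(=O)c2ccccc2)=C(O)/C(=C/C=C(C)C)C1=O | intermediate (not isolated)
13 | 6-benzoyl-5,7-dihydroxy-2,2-dimethyl-8-(3-methylbut-2-enyl)-2H-chromene (achiral) | CC(C)=CCc1c(O)c(C(=O)c2ccccc2)c(O)c2c1OC(C)(C)C=C2 | target

Total step count: 5. Longest linear sequence: 5 steps (1 → 4 → 6 → 8 → 10 → 13).

Steps most likely to fail

Step 3. The doubly deprotonated pyrone may resist addition of methoxide. The opened chain may also relactonise, or fragment by retro-Claisen cleavage, faster than it forms the carbon–carbon bond. The fallback sets out from 2 and comes back at 8. Commercial 2,4,6-trihydroxybenzophenone (O=C(c1ccccc1)c1c(O)cc(O)cc1O) is C-alkylated with a deficiency of 2 in aqueous KOH at 0 °C. This is the classical C-prenylation of an acylphloroglucinol anion in a protic medium. The benzene ring is then bought rather than built, and the monoprenylated product is separated from doubly alkylated material. No compound outside the list is made (F0).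

Step 4. Alkylation may spread over the three hydroxyls or onto ring carbon. It may also stall, because the delocalised phenoxide is a poor nucleophile towards a tertiary centre. The fallback sets out from 8 and comes back at 13.
- 8 is condensed with 3-methylbut-2-enal (CC(C)=CC=O, 1.5 equiv) under ethylenediammonium diacetate catalysis (10 mol %) in refluxing toluene.
- The free ring carbon adds to the iminium ion, loss of water gives o-quinone methide 12, and this closes as in step 5, so no aryl ether has to be made.
- Under these proton-exchanging conditions either flanking oxygen can close, so a chromatographic separation of regioisomeric chromenes must be expected.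
- No compound outside the list is made (F0).

Step 5. After the Claisen shift the allenyl carbon lies between two hydroxyls, and the ketone can hold only one of its two ortho hydroxyls at a time. Hydrogen transfer and ring closure through the oxygen ortho to the benzoyl group may therefore compete with closure through the para oxygen. The fallback sets out from 10 and comes back at 13.
- The two hydroxyls beside the ketone are capped with Ac2O, Et3N and DMAP in CH2Cl2 to give 2,6-diacetoxy-4-(2-methylbut-3-yn-2-yloxy)-3-(3-methylbut-2-enyl)benzophenone F1.
- Heating in o-xylene at 140 °C then leaves the oxygen released by the Claisen shift as the only one able to deliver hydrogen and to close. This gives 6-benzoyl-2,2-dimethyl-8-(3-methylbut-2-enyl)-2H-chromene-5,7-diyl diacetate F2.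
- Catalytic K2CO3 in MeOH at rt removes both acetates and gives 13.

Further compounds
F0 | step 3 | none | none
F0 | step 4 | none | none
F1 | step 5 | 2,6-diacetoxy-4-(2-methylbut-3-yn-2-yloxy)-3-(3-methylbut-2-enyl)benzophenone | CC(C)=CCc1c(OC(C)(C)C#C)cc(OC(C)=O)c(C(=O)c2ccccc2)c1OC(C)=O
F2 | step 5 | 6-benzoyl-2,2-dimethyl-8-(3-methylbut-2-enyl)-2H-chromene-5,7-diyl diacetate | CC(C)=CCc1c(OC(C)=O)c(C(=O)c2ccccc2)c(OC(C)=O)c2c1OC(C)(C)C=C2
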